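The pyranone ring is read as an aldol whose hydroxyl is arylated: C2 is a carbinol carbon β to the C4 ketone, and its oxygen O1 sits on C8a, ortho to the C4 acyl group on ring A. Cutting C2–C3 and O1–C8a together makes O1 and C2 the carbonyl group of an aldehyde. In one operation a catalytic enantioselective Mukaiyama aldol sets C2, and the silyl ether formed, unmasked by fluoride, closes the ring by SNAr at C8a. The precursor is the silyl enol ether of a 2'-fluoroacetophenone whose two bromines, ortho and para to fluorine, activate the SNAr and later become the C6 and C8 prenyl groups.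

Key step: step 5

Remark (assumption): 4-(methoxymethoxy)benzaldehyde 7 is taken as a purchased compound, and in step 5 the catalyst enantiomer is the one that directs the enol silane to the Si face of the aldehyde (3S in 8, 2S in 9); the sense of induction is to be checked on the first run and the mirror-image catalyst, from the other tryptophan enantiomer, used if required.

Step 1
Reactants: 1 1-fluoro-3,5-dimethoxybenzene
Product: 3 1-(2-fluoro-6-hydroxy-4-methoxyphenyl)ethan-1-one, via 2-fluoro-4,6-dimethoxyacetophenone 2 (not isolated)
Conditions: AcCl (1.2 equiv), AlCl3 (3 equiv), CH2Cl2, 0 °C → reflux; aq. HCl work-up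
Reagents that add atoms: acetyl chloride, CC(=O)Cl
Why: Friedel–Crafts acylation should take place ortho to fluorine and para to a methoxy group (the usual site for 5-substituted 1,3-dimethoxybenzenes, the position between the two methoxy groups being more hindered), and excess AlCl3 then cleaves only the methyl ether ortho to the new carbonyl through the six-membered aluminium chelate, leaving the para methoxy group that becomes the C7 OMe.

Step 2
Reactants: 3 1-(2-fluoro-6-hydroxy-4-methoxyphenyl)ethan-1-one
Product: 4 1-(3,5-dibromo-2-fluoro-6-hydroxy-4-methoxyphenyl)ethan-1-one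
Conditions: NBS (2.1 equiv), MeCN, 0 °C → rt, dark
Reagents that add atoms: N-bromosuccinimide, O=C1CCC(=O)N1Br
Why: Electrophilic aromatic bromination of the phenol fills the only two free ring positions, which are ortho and para to the hydroxyl and both ortho to the methoxy group, so no regiochemical choice arises.

Step 3
Reactants: 4 1-(3,5-dibromo-2-fluoro-6-hydroxy-4-methoxyphenyl)ethan-1-one
Product: 5 1-[3,5-dibromo-2-fluoro-4-methoxy-6-(methoxymethoxy)phenyl]ethan-1-one
Conditions: NaH (1.2 equiv), MOMCl (1.3 equiv), DMF, 0 °C → rt
Reagents that add atoms: chloromethyl methyl ether, COCCl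
Why: Williamson-type O-alkylation of the phenoxide with the reactive α-chloro ether gives the MOM acetal, which keeps the later C5 oxygen from forming a phenoxide that would deactivate the ring towards SNAr and interfere with the enolate chemistry.

Step 4
Reactants: 5 1-[3,5-dibromo-2-fluoro-4-methoxy-6-(methoxymethoxy)phenyl]ethan-1-one
Product: 6 ({1-[3,5-dibromo-2-fluoro-4-methoxy-6-(methoxymethoxy)phenyl]ethenyl}oxy)trimethylsilane
Conditions: LiHMDS (1.1 equiv), THF, −78 °C; TMSCl (1.3 equiv), −78 → 0 °C; pentane, filtration, used crude
Reagents that add atoms: chlorotrimethylsilane, C[Si](C)(C)Cl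
Why: Kinetic deprotonation of the methyl ketone and O-silylation of the lithium enolate (silyl enol ether formation) is safe here because the ring carries no hydrogen and aryl bromides do not exchange with LiHMDS at −78 °C.

Step 5
Reactants: 6 ({1-[3,5-dibromo-2-fluoro-4-methoxy-6-(methoxymethoxy)phenyl]ethenyl}oxy)trimethylsilane; 7 4-(methoxymethoxy)benzaldehyde
Product: 9 (2S)-6,8-dibromo-7-methoxy-5-(methoxymethoxy)-2-[4-(methoxymethoxy)phenyl]-2,3-dihydro-4H-chromen-4-one, via β-silyloxy ketone 8 (not isolated)
Conditions: (i) 7 (1.2 equiv), chiral B-n-butyl-1,3,2-oxazaborolidin-5-one from N-tosyltryptophan (20 mol %), EtCN, −78 °C, until 6 is consumed; (ii) TBAT (0.3 equiv), THF, −78 → −20 °C; AcOH quench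
Reagents that add atoms: none
Why: The chiral boron Lewis acid activates aldehyde 7 and enol silane 6 adds through an open transition state to its Si face (Mukaiyama aldol with silyl transfer, giving 8); fluoride then unmasks the C2 alkoxide, which adds to C8a and expels fluoride (addition–elimination, SNAr), and the fluoride released desilylates the next molecule, so that Me3SiF is the only by-product. The closest known reactions are the oxazaborolidinone-catalysed Mukaiyama aldol of aryl methyl ketone enol silanes with aromatic aldehydes and the base-mediated cyclisation of 1-(2-fluoroaryl)-3-hydroxy ketones to chroman-4-ones. The pyranone ring closes at C8a as a six-membered addition–elimination, formally 6-endo-trig because C8a is the β-carbon of the C8a=C4a–C4=O unit that takes up the charge, which is a favoured mode. The C2 stereocentre is set by the catalyst in the aldol stage (enantioface control, no diastereomer question) and is not touched by the O-arylation, in which the C2–O bond stays intact. The step needs displacement of F in preference to Br and OMOM, secured by F being the best SNAr leaving group and the only halogen ortho to the carbonyl. It also needs ring closure to outrun retro-aldol and E1cB loss of the alkoxide, which the two bromines ortho and para to fluorine, the low temperature and the substoichiometric fluoride charge should secure.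

Step 6
Reactants: 9 (2S)-6,8-dibromo-7-methoxy-5-(methoxymethoxy)-2-[4-(methoxymethoxy)phenyl]-2,3-dihydro-4H-chromen-4-one
Product: 10 (2S)-7-methoxy-5-(methoxymethoxy)-2-[4-(methoxymethoxy)phenyl]-6,8-bis(3-methylbut-2-en-1-yl)-2,3-dihydro-4H-chromen-4-one
Conditions: tributyl(3-methylbut-2-en-1-yl)stannane (3 equiv), Pd(P(t-Bu)3)2 (10 mol %), DMF (degassed), 80 °C
Reagents that add atoms: tributyl(3-methylbut-2-en-1-yl)stannane, CCCC[Sn](CCCC)(CCCC)CC=C(C)C
Why: Migita–Kosugi–Stille coupling under neutral conditions replaces both aryl bromides, the allyl–palladium intermediate undergoing reductive elimination at its CH2 terminus to give the linear 3-methylbut-2-enyl groups, and the absence of base leaves the enolisable C3 and therefore the C2 stereocentre untouched.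

Step 7
Reactants: 10 (2S)-7-methoxy-5-(methoxymethoxy)-2-[4-(methoxymethoxy)phenyl]-6,8-bis(3-methylbut-2-en-1-yl)-2,3-dihydro-4H-chromen-4-one
Product: 11 (2S)-5-hydroxy-2-(4-hydroxyphenyl)-7-methoxy-6,8-bis(3-methylbut-2-en-1-yl)-2,3-dihydro-4H-chromen-4-one
Conditions: 3 M HCl, MeOH, rt → 40 °C
Reagents that add atoms: none
Why: Acid-catalysed acetal methanolysis removes both MOM groups (the peri 5-O-MOM fastest, assisted by the C4 carbonyl) under conditions mild enough that the trisubstituted alkenes are not protonated and the C2–O1 bond is not ionised, so the 2S configuration is kept.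

Compound list
1 | 1-fluoro-3,5-dimethoxybenzene | COc1cc(F)cc(OC)c1 | starting material
2 | 1-(2-fluoro-4,6-dimethoxyphenyl)ethan-1-one | CC(=O)c1c(F)cc(OC)cc1OC | intermediate
3 | 1-(2-fluoro-6-hydroxy-4-methoxyphenyl)ethan-1-one | CC(=O)c1c(F)cc(OC)cc1O | intermediate
4 | 1-(3,5-dibromo-2-fluoro-6-hydroxy-4-methoxyphenyl)ethan-1-one | CC(=O)c1c(F)c(Br)c(OC)c(Br)c1O | intermediate
5 | 1-[3,5-dibromo-2-fluoro-4-methoxy-6-(methoxymethoxy)phenyl]ethan-1-one | CC(=O)c1c(F)c(Br)c(OC)c(Br)c1OCOC | intermediate
6 | ({1-[3,5-dibromo-2-fluoro-4-methoxy-6-(methoxymethoxy)phenyl]ethenyl}oxy)trimethylsilane | C=C(O[Si](C)(C)C)c1c(F)c(Br)c(OC)c(Br)c1OCOC | intermediate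
7 | 4-(methoxymethoxy)benzaldehyde | COCOc1ccc(C=O)cc1 | starting material
8 | (3S)-1-[3,5-dibromo-2-fluoro-4-methoxy-6-(methoxymethoxy)phenyl]-3-[4-(methoxymethoxy)phenyl]-3-[(trimethylsilyl)oxy]propan-1-one | C[Si](C)(C)O[C@H](c1ccc(OCOC)cc1)CC(=O)c1c(F)c(Br)c(OC)c(Br)c1OCOC | intermediate
9 | (2S)-6,8-dibromo-7-methoxy-5-(methoxymethoxy)-2-[4-(methoxymethoxy)phenyl]-2,3-dihydro-4H-chromen-4-one | COc1c(Br)c(OCOC)c2c(c1Br)O[C@H](c1ccc(OCOC)cc1)CC2=O | intermediate
10 | (2S)-7-methoxy-5-(methoxymethoxy)-2-[4-(methoxymethoxy)phenyl]-6,8-bis(3-methylbut-2-en-1-yl)-2,3-dihydro-4H-chromen-4-one | COc1c(CC=C(C)C)c(OCOC)c2c(c1CC=C(C)C)O[C@H](c1ccc(OCOC)cc1)CC2=O | intermediate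
11 | (2S)-5-hydroxy-2-(4-hydroxyphenyl)-7-methoxy-6,8-bis(3-methylbut-2-en-1-yl)-2,3-dihydro-4H-chromen-4-one | COc1c(CC=C(C)C)c(O)c2c(c1CC=C(C)C)O[C@H](c1ccc(O)cc1)CC2=O | target

Total step count: 7. Longest linear sequence: 7 steps (1 → 11); aldehyde 7 enters in step 5.

Steps most likely to fail

Step 5. The unmasked C2 alkoxide may revert to enolate and aldehyde (retro-aldol) or lose water by E1cB before it closes the ring, which would erode enantiomeric purity or yield. The catalyst may also discriminate poorly between the faces of the electron-rich aldehyde. The fallback sets out from 5 and comes back at 9, building the ring first and adding the aryl group last. Ketone 5 is condensed with ethyl formate (NaH, THF, 0 °C → rt). The sodium enolate of the resulting β-keto aldehyde should close by SNAr of its oxygen at the fluorinated carbon to give 6,8-dibromo-7-methoxy-5-(methoxymethoxy)-4H-chromen-4-one F1. Enantioselective Pd(II)-catalysed conjugate addition of 4-(methoxymethoxy)phenylboronic acid to F1 then gives 9. Conditions for this addition are Pd(OCOCF3)2, the t-BuPyOx enantiomer that gives 2S, NH4PF6, H2O, ClCH2CH2Cl, 60 °C.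

Step 6. Allyl transposition during transmetalation or reductive elimination may deliver 1,1-dimethylallyl groups, and the sequence may stall after the first coupling because each bromide is flanked by two oxygen substituents. The fallback sets out from 9 and comes back at 10. A double Stille coupling with allyltributylstannane (same catalyst, DMF, 80 °C), which poses no regiochemical question and is less hindered, should give (2S)-7-methoxy-5-(methoxymethoxy)-2-[4-(methoxymethoxy)phenyl]-6,8-di(prop-2-en-1-yl)-2,3-dihydro-4H-chromen-4-one F2. Olefin cross-metathesis of F2 with excess 2-methyl-2-butene (second-generation ruthenium benzylidene catalyst, CH2Cl2, 40 °C) then converts both allyl groups into 3-methylbut-2-enyl groups and gives 10.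

Step 7. Once freed, the C5 hydroxyl may add to the C6 prenyl alkene under acid (chroman formation), or methanol or water may add to the prenyl groups before the slower 4'-O-MOM cleavage is complete. The fallback sets out from 9 and comes back at 11 by reversing the order of the last two operations. Treating 9 with 3 M HCl in MeOH removes both MOM groups while no alkene is present and gives (2S)-6,8-dibromo-5-hydroxy-2-(4-hydroxyphenyl)-7-methoxy-2,3-dihydro-4H-chromen-4-one F3. Double Stille prenylation of the free diphenol F3 under the neutral conditions of step 6 then gives 11 directly.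

Further compounds
F1 | step 5 | 6,8-dibromo-7-methoxy-5-(methoxymethoxy)-4H-chromen-4-one | COCOc1c(Br)c(OC)c(Br)c2occc(=O)c12
F2 | step 6 | (2S)-7-methoxy-5-(methoxymethoxy)-2-[4-(methoxymethoxy)phenyl]-6,8-di(prop-2-en-1-yl)-2,3-dihydro-4H-chromen-4-one | COc1c(CC=C)c(OCOC)c2c(c1CC=C)O[C@H](c1ccc(OCOC)cc1)CC2=O
F3 | step 7 | (2S)-6,8-dibromo-5-hydroxy-2-(4-hydroxyphenyl)-7-methoxy-2,3-dihydro-4H-chromen-4-one | COc1c(Br)c(O)c2c(c1Br)O[C@H](c1ccc(O)cc1)CC2=O
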